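The runs were generated by integration with made-up constants, and the scatter is random.

In this flask the time the remaining reagent would last at the present rate shrinks far more slowly than the reagent itself, and we reckon with that lag.

| setting | delta | flask |
|---|---|---|
| starting material | 1.5 M | 1.5 M |
| reagent | 0.90 M | 0.900 M |
| free catalyst | 15 mM | 15 mM |
| added ligand | 66 mM | 66 mM |
| remark | the very flask that is asked about, followed so far |  |

delta run (percent of the starting material charged)

| time / min | product / % | starting material / % |
|---|---|---|
| 10.0 | 28.3 | 71.4 |
| 20.0 | 46.2 | 52.7 |
| 30.0 | 55.3 | 44.9 |
| 40.0 | 58.6 | 41.2 |
| 50.0 | 59.1 | 40.7 |

(each reading ± 0.5 percentage points)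

1. apparent order in free catalyst when 5.0% of the starting material are converted (percent change of the rate of making product for one percent more free catalyst charged)
2. apparent order in reagent when 5.0% of the starting material are converted (percent change of the rate of making product for one percent more reagent charged)

- the numbers in the tables scatter with a standard deviation of 0.5 percentage points
- no earlier run changes the charge of free catalyst; that part of a forecast is a guess
- what is bound to the catalyst counts as converted
- no earlier run changes the charge of reagent; that part of a forecast is a guess

Product levels off at 59.1% of the starting material, against the 60.0% that the reagent charge allows, so reagent is the limiting reagent, used one for one. Reagent left is then this cap minus product, and we call reagent left over rate the lasting time.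

The first interval has 45.8% left on average and lasts 16.2 min. The last useful interval, ending at 40.0 min, has 3.05% left and lasts 9.24 min.

We freeze one thing: a turn of the catalyst is a wait for reagent, going as one over [reagent], plus a remainder taken as constant. Lasting time is then a straight line in [reagent], with slope 16.3 min per unit of that fraction. Its value at no reagent, 8.75 min, is the waiting floor.

The middle intervals test the line: 12.7 min against 12.4 min, then 10.2 min against 10.3 min.

Floor over lasting time is the waiting share of a turn, and that share is the order in the reagent present. At 5.0% conversion, 55.0% is left, the line gives 17.7 min, and the share is 49.4%. One percent more charge raises the reagent present by 1.09 percent, so we commit to 0.539. This is a reading: starting material falls alongside, and the floor hangs on one small step of product. For the catalyst we guess order 1, with added ligand at 4.40 times the charge of free catalyst.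

The forecast says 1 in free catalyst and 0.65 in reagent, higher than ours in reagent, noting that “both concentrations fall together”.

The flask gives 1.0 in free catalyst and 0.54 in reagent.

    reagent + free catalyst → catalyst intermediate A (k = 0.262 M⁻¹ s⁻¹)
    catalyst intermediate A ⇌ catalyst intermediate B (K = 98.0, k = 0.357 s⁻¹)
    starting material + catalyst intermediate B ⇌ catalyst intermediate C (K = 54.0 M⁻¹, k = 1.28 M⁻¹ s⁻¹)
    catalyst intermediate C → by-product + catalyst intermediate D (k = 0.196 s⁻¹)
    catalyst intermediate D → free catalyst + product (k = 1.47 s⁻¹)
    free catalyst + added ligand ⇌ idle complex, settled at all times (K = 16.3 M⁻¹)

Reagent enters the round in one step, on free catalyst, and free catalyst pairs with added ligand as idle complex. At 0.300 h the flask has 26.8% of its reagent charge, and the floor gives a waiting share of 76.9%; the flask then holds 38.5% of its catalyst as free catalyst and 37.9% as idle complex, together 76.4%, and 23.6% as catalyst intermediates A, B, C and D.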